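I could not read a mechanism out of winter readings that scatter by 1.5 percentage points, but I could read two times from them.

| flask | substrate | reagent | remark | time |
|---|---|---|---|---|
| winter | 0.0050 M | 0.015 M | run made earlier |  |
| flask | 0.010 M | 0.0150 M |  | 6.0 d |

winter run (percent of the substrate charged): time / h: first product / % = 4.00: 3; 10.0: 7; 20.0: 11; 30.0: 15; 40.0: 16

(readings scatter by 1.5 percentage points)

- the analysis behind the earlier runs scatters by 1.5 percentage points, standard deviation

- the best time, 6.0 d at the latest, for first product
- the amount of first product, in percent of the substrate charged, at that time

The first is the making time, 143 h: the winter run's whole charge taken at its early pace of 7% in 10.0 h, which I treated as a pseudo-first-order pace at the charged 0.015 M of reagent. The second is the loss time. From 20.0 h to 40.0 h the winter readings still rose, but from 11% to 16%, slower than at first. I put the pace lost against the midway level of 13.5%, and that level over the lost pace gave the loss time, 30.0 h. Their ratio is the balance level, 21.0%, the share of the charge at which making and loss match, and it carries the scatter of those readings. The flask charges the same reagent, so I kept the making time. I assumed the loss time unchanged, though the substrate is twice the winter charge. After 3 loss times the rise is about over, so I reckoned 21.0% near 3.75 d, sooner than the limit of 6.0 d.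

The forecast, which differs from my reckoning, gave 19% at 3.9 d, holding that “Yield depends only on reagent exposure”.

The flask gave 14.5% at 2.67 d, lower than my level and earlier than my time.

    substrate + reagent → first product (k = 0.663 /M/h)
    reagent + first product → double product (k = 0.607 /M/h)
    substrate + first product → side product (k = 1.33 /M/h)
    2 reagent → homo dimer (k = 0.674 /M/h)
    first product ⇌ isomer of the product (K = 0.389, k = 0.00979 /h)

A neighbouring flask differs from this flask in holding 0.0037 M of reagent. Its making time stretches with the reagent ratio to 24.1 d, and with the loss time kept, its balance level comes to 5.18%. That neighbouring flask gave 6.00%, more than this level, and at 6.0 d it still held 75.0% of its substrate.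

(The numbers in the tables stem from a simulated flask from invented constants, noise included.)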